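**Plan**

- Retrosynthesis: both C–Br bonds go back to vinyl bromides (C4=C5, C4′=C5′; last step). The C8–OAc / C1′–OH / C2–OH array goes back to an aldol bond C1–C8 between a trans-hydrindane enol silyl ether and an achiral bromodienal. Ring B is cut at C4′–C5′ and C2′–C3′.
- Enabling feature: in ring B, C4′ (CBr) lies between the quaternary C3′ (CMe2) and C5′H2 and is 1,4 to C1′, which carries the exocyclic carbon C8. At the 1,3-diene level (C1′=C6′–C5′=C4′Br) this ring is the 6π-electrocyclisation product of a (Z)-hexatriene with termini C2′H2 and C3′Me2, i.e. of a sulfolene-derived dienyl sulfinate coupled to Me2C=CBr2.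
- Forward order: ring B (step 1), then dienal 7. The hydrindane six-ring comes from 2-methylcyclohexane-1,3-dione, the cyclopentenone by aldol condensation. The fragments are joined at C1–C8 (step 17), then C2 and C1′ are set, and both bromides come last.
- Stereochemistry: C3a by enzymatic desymmetrisation. Relayed from it: C7 (axial γ-hydroxylation), C7a (hydride anti to the angular methyl), C1/C8 (aldol), C2 (chelate-controlled reduction), C1′ (C8–OH-directed epoxidation). C4 and C4′ come from radical hydrogenation that leaves both Br equatorial.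

Key step: step 1

Remark (assumption and labels): 1 and 2 are taken as purchasable (1 is otherwise two steps from 3-sulfolene, 2 one step from acetone). Hydrindane atoms are C1–C7a as in the target, with the angular methyl on C3a defined as β. C8 is the carbinol carbon between the rings. Ring B is C1′ (carbinol), C2′ (CH2), C3′ (CMe2), C4′ (CBr), C5′, C6′.

**Route**

Step 1
Reactants: 1 methyl 2,5-dihydrothiophene-3-carboxylate 1,1-dioxide; 2 1,1-dibromo-2-methylprop-1-ene
Product: 5 methyl 4-bromo-5,5-dimethylcyclohexa-1,3-diene-1-carboxylate, via potassium dienylsulfinate 3 (not isolated), via bromotriene ester 4 (not isolated)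
Conditions: K2CO3, 1,4-dioxane, rt; then 2 (3 equiv), Pd(OAc)2 (5 mol%), XPhos (10 mol%), BHT, 100 °C
Reagents that add atoms: none
Why: Proposed new method: base opens the sulfolene by E1cB through the ester-stabilised carbanion at the CH2 remote from the ester-bearing carbon (future C5′), so sulfur stays on that carbon and the ring geometry is carried over as the (Z)-dienyl sulfinate 3; Pd(0) inserts into one C–Br bond of the symmetrical gem-dibromide, the sulfinate transmetalates, SO2 is lost and reductive elimination forms C5′–C4′ with retention to give the (3Z)-triene 4. The s-cis,Z,s-cis triene then closes thermally by a disrotatory 6π-electrocyclisation between its CH2 terminus and its CMe2 terminus, which forms C2′–C3′ and the quaternary carbon and leaves the second bromine as the C4′ vinyl bromide. The closest known reaction types are the Pd-catalysed desulfinative dienylation of aryl and alkenyl halides with sulfolenes and cross-coupling/6π-electrocyclisation cascades; untested are the ester-bearing sulfolene, the tetrasubstituted gem-dibromoalkene and the ring closure in the same flask. No stereocentre is formed because both termini carry two identical groups, so only the alkene geometry matters and it is fixed by the five-membered ring of 1. The step needs regioselective ring opening (secured by the vinylogous acidity of the CH2 that is γ to the ester), mono-coupling (secured by excess 2, by the absence of a vinylic H that would allow alkyne formation, and by the hindered C–Br of 4 and 5 next to CMe2) and ring closure faster than diene oligomerisation (the ester on the triene lowers the barrier, the inward methyl raises it, hence 100 °C).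

Step 2
Reactants: 5 methyl 4-bromo-5,5-dimethylcyclohexa-1,3-diene-1-carboxylate
Product: 6 (4-bromo-5,5-dimethylcyclohexa-1,3-dien-1-yl)methanol
Conditions: DIBAL-H (2.2 equiv), CH2Cl2, −78 °C
Reagents that add atoms: none
Why: DIBAL-H 1,2-reduction of the conjugated ester should give the primary dienyl alcohol, the hindered C(sp2)–Br being inert to the aluminium hydride at −78 °C.

Step 3
Reactants: 6 (4-bromo-5,5-dimethylcyclohexa-1,3-dien-1-yl)methanol
Product: 7 4-bromo-5,5-dimethylcyclohexa-1,3-diene-1-carbaldehyde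
Conditions: MnO2, CH2Cl2, rt
Reagents that add atoms: none
Why: MnO2 oxidation is selective for the dienylic alcohol and stops at the aldehyde.

Step 4
Reactants: 8 2-methylcyclohexane-1,3-dione; 9 allyl bromide
Product: 10 2-allyl-2-methylcyclohexane-1,3-dione
Conditions: 1 M NaOH, H2O, rt
Reagents that add atoms: none
Why: C-alkylation of the cyclic 1,3-dione enolate with an allylic halide forms the prochiral quaternary carbon (future C3a).

Step 5
Reactants: 10 2-allyl-2-methylcyclohexane-1,3-dione
Product: 11 (2S,3S)-2-allyl-3-hydroxy-2-methylcyclohexan-1-one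
Conditions: ketoreductase (baker's-yeast type, selected for the (2S,3S) alcohol), NADP+ (cat.), i-PrOH, phosphate buffer pH 7, 30 °C
Reagents that add atoms: none
Why: enzymatic desymmetrising reduction of one of the two enantiotopic carbonyls, the selectivity known for baker's yeast on this dione class, should set the quaternary centre (2S, future C3a) and the carbinol (3S, OH cis to allyl) under enzyme control.

Step 6
Reactants: 11 (2S,3S)-2-allyl-3-hydroxy-2-methylcyclohexan-1-one
Product: 12 (6S,7S)-6-allyl-6-methyl-1,4-dioxaspiro[4.5]decan-7-ol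
Conditions: ethylene glycol, PPTS (cat.), benzene, reflux (Dean–Stark)
Reagents that add atoms: ethylene glycol OCCO
Why: acid-catalysed ketalisation masks the remaining ketone (future C4 carbonyl), and the β-hydroxy ketone cannot dehydrate because the carbon between the two functions is quaternary.

Step 7
Reactants: 12 (6S,7S)-6-allyl-6-methyl-1,4-dioxaspiro[4.5]decan-7-ol
Product: 13 (6S)-6-allyl-6-methyl-1,4-dioxaspiro[4.5]decan-7-one
Conditions: Dess–Martin periodinane, CH2Cl2, rt
Reagents that add atoms: none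
Why: Dess–Martin oxidation converts the carbinol into the future C7a ketone, so the two carbonyl carbons of the dione are now differentiated and only C3a carries the stereochemical information.

Step 8
Reactants: 13 (6S)-6-allyl-6-methyl-1,4-dioxaspiro[4.5]decan-7-one
Product: 14 (6S)-6-allyl-6,8-dimethyl-1,4-dioxaspiro[4.5]decan-7-one (both epimers at the new methyl-bearing carbon, hydrindane C7)
Conditions: LDA, THF, −78 °C; MeI
Reagents that add atoms: iodomethane CI
Why: kinetic enolate alkylation, the ketone being able to enolise only towards C7, introduces the C7 methyl regiospecifically; the new centre is not controlled and is erased in step 11.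

Step 9
Reactants: 14 (6S)-6-allyl-6,8-dimethyl-1,4-dioxaspiro[4.5]decan-7-one
Product: 15 (6S)-6,8-dimethyl-6-(2-oxopropyl)-1,4-dioxaspiro[4.5]decan-7-one
Conditions: PdCl2 (10 mol%), CuCl (co-catalyst), O2 (1 atm), DMF/H2O 7:1, rt
Reagents that add atoms: water O
Why: Tsuji–Wacker oxidation turns the terminal alkene into the methyl ketone (Markovnikov) and gives the 1,4-diketone.

Step 10
Reactants: 15 (6S)-6,8-dimethyl-6-(2-oxopropyl)-1,4-dioxaspiro[4.5]decan-7-one
Product: 16 (3aS)-4,4-ethylenedioxy-3a,7-dimethyl-3,3a,4,5,6,7-hexahydro-2H-inden-2-one (enone C1=C7a, C7 epimers)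
Conditions: KOH, MeOH, 60 °C
Reagents that add atoms: none
Why: base-mediated intramolecular aldol condensation of the 1,4-diketone (methyl ketone enolate onto the ring carbonyl, then dehydration) closes the cyclopentenone.

Step 11
Reactants: 16 (3aS)-4,4-ethylenedioxy-3a,7-dimethyl-3,3a,4,5,6,7-hexahydro-2H-inden-2-one
Product: 17 (3aS)-2-(tert-butyldimethylsilyloxy)-4,4-ethylenedioxy-3a,7-dimethyl-3a,4,5,6-tetrahydro-3H-indene (diene C1=C2, C7=C7a)
Conditions: TBSOTf, Et3N, CH2Cl2, 0 °C to rt
Reagents that add atoms: tert-butyldimethylsilyl triflate CC(C)(C)[Si](C)(C)OS(=O)(=O)C(F)(F)F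
Why: soft enolisation under equilibrating conditions should give the through-conjugated 2-silyloxy diene by loss of the γ-hydrogen at C7, so both C7 epimers converge.

Step 12
Reactants: 17 (3aS)-2-(tert-butyldimethylsilyloxy)-4,4-ethylenedioxy-3a,7-dimethyl-3a,4,5,6-tetrahydro-3H-indene
Product: 19 (3aS,7R)-7-hydroxy-3a,7-dimethyl-3,3a,6,7-tetrahydro-2H-indene-2,4(5H)-dione (7β-OH, enone C1=C7a), via hydroxy enone ketal 18 (not isolated)
Conditions: mCPBA, NaHCO3, CH2Cl2, −20 °C; then 1 M HCl, THF, rt
Reagents that add atoms: 3-chloroperbenzoic acid OOC(=O)c1cccc(Cl)c1; water O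
Why: vinylogous Rubottom oxidation, in which the peracid attacks the electron-rich terminus C7 of the dienol ether axially on the β-face (as in the 6β-hydroxylation of steroidal 3,5-dienol ethers), should set C7 (β-OH, α-Me), and aqueous acid then removes silyl residues and the dioxolane.

Step 13
Reactants: 19 (3aS,7R)-7-hydroxy-3a,7-dimethyl-3,3a,6,7-tetrahydro-2H-indene-2,4(5H)-dione
Product: 20 7-O-trimethylsilyl ether of 19
Conditions: N-(trimethylsilyl)imidazole, CH2Cl2, rt
Reagents that add atoms: N-(trimethylsilyl)imidazole C[Si](C)(C)n1ccnc1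
Why: silyl transfer from TMS-imidazole protects the tertiary alcohol without enolising either ketone.

Step 14
Reactants: 20 7-O-trimethylsilyl ether of 19
Product: 21 (3aS,7R,7aS)-3a,7-dimethyl-2-(triethylsilyloxy)-7-(trimethylsilyloxy)-3,3a,5,6,7,7a-hexahydro-4H-inden-4-one (enol ether C1=C2, 7a-H α, trans-fused)
Conditions: RhCl(PPh3)3 (2 mol%), Et3SiH, benzene, 60 °C
Reagents that add atoms: triethylsilane CC[SiH](CC)CC
Why: Rh-catalysed 1,4-hydrosilylation of the enone delivers hydride to C7a from the α-face, anti to the angular methyl and the 7β-silyloxy group, which sets the trans ring fusion and gives the regiodefined enol silyl ether, while the hindered saturated C4 ketone is not hydrosilylated by a monohydrosilane.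

Step 15
Reactants: 21 (3aS,7R,7aS)-3a,7-dimethyl-2-(triethylsilyloxy)-7-(trimethylsilyloxy)-3,3a,5,6,7,7a-hexahydro-4H-inden-4-one
Product: 22 (3aS,7R,7aS)-3a,7-dimethyl-2-(triethylsilyloxy)-7-(trimethylsilyloxy)-3a,6,7,7a-tetrahydro-3H-inden-4-yl trifluoromethanesulfonate
Conditions: KHMDS, THF, −78 °C; PhNTf2
Reagents that add atoms: N-phenylbis(trifluoromethanesulfonimide) O=S(=O)(N(c1ccccc1)S(=O)(=O)C(F)(F)F)C(F)(F)F
Why: kinetic deprotonation of the C4 ketone, which can enolise only towards C5, and O-triflation give the enol triflate, the silyl enol ether and silyl ether being stable to the amide base.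

Step 16
Reactants: 22 (3aS,7R,7aS)-3a,7-dimethyl-2-(triethylsilyloxy)-7-(trimethylsilyloxy)-3a,6,7,7a-tetrahydro-3H-inden-4-yl trifluoromethanesulfonate
Product: 23 (3aS,7R,7aS)-4-bromo-3a,7-dimethyl-2-(triethylsilyloxy)-7-(trimethylsilyloxy)-3a,6,7,7a-tetrahydro-3H-indene
Conditions: Ni(cod)2 (10 mol%), LiBr, DMA/THF, rt
Reagents that add atoms: lithium bromide [Li+].[Br-]
Why: Ni-catalysed halide exchange of the enol triflate (oxidative addition, triflate/bromide metathesis, C–Br reductive elimination) gives the C4 vinyl bromide under neutral conditions.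

Step 17
Reactants: 23 (3aS,7R,7aS)-4-bromo-3a,7-dimethyl-2-(triethylsilyloxy)-7-(trimethylsilyloxy)-3a,6,7,7a-tetrahydro-3H-indene; 7 4-bromo-5,5-dimethylcyclohexa-1,3-diene-1-carbaldehyde
Product: 25 (1R,3aS,7R,7aS)-4-bromo-1-[(R)-(4-bromo-5,5-dimethylcyclohexa-1,3-dien-1-yl)(hydroxy)methyl]-7-hydroxy-3a,7-dimethyl-1,3,3a,6,7,7a-hexahydro-2H-inden-2-one (side chain 1α), via bis-silyl aldol ether 24 (not isolated)
Conditions: TASF (0.2 equiv), THF, −78 °C; then HF·pyridine, pyridine, THF, 0 °C
Reagents that add atoms: none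
Why: in this fluoride-promoted (naked enolate) aldol addition the aldehyde should approach C1 on the α-face, anti to the C7a–C7 bond and the angular methyl, and the open extended transition state of such aldols gives the syn adduct irrespective of enolate geometry, which sets C1 (α side chain) and C8 (R), after which buffered HF cleaves both silyl groups.

Step 18
Reactants: 25 aldol adduct
Product: 26 (R)-[(1S,2R,3aS,7R,7aS)-4-bromo-2,7-dihydroxy-3a,7-dimethyl-2,3,3a,6,7,7a-hexahydro-1H-inden-1-yl](4-bromo-5,5-dimethylcyclohexa-1,3-dien-1-yl)methanol (2α-OH)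
Conditions: Et2BOMe, NaBH4, THF/MeOH 4:1, −78 °C; MeOH azeotrope
Reagents that add atoms: none
Why: in this Narasaka–Prasad reduction the diethylboron chelate of the β-hydroxy ketone lies on the α-face, so external hydride adds to C2 from the β-face and should give the 1,3-syn diol (2α-OH).

Step 19
Reactants: 26 syn diol
Product: 27 (R)-[(1S,2R,3aS,7R,7aS)-4-bromo-2,7-dihydroxy-3a,7-dimethyl-2,3,3a,6,7,7a-hexahydro-1H-inden-1-yl][(1R,6R)-4-bromo-3,3-dimethyl-7-oxabicyclo[4.1.0]hept-4-en-1-yl]methanol (epoxide across C1′–C6′)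
Conditions: VO(acac)2 (5 mol%), t-BuOOH, CH2Cl2, 0 °C
Reagents that add atoms: tert-butyl hydroperoxide CC(C)(C)OO
Why: vanadium-catalysed hydroxyl-directed epoxidation acts on the allylic alkene C1′=C6′ only, and A(1,2) strain between the C8 substituents and C2′H2 should give the erythro epoxy alcohol, which sets C1′ from C8.

Step 20
Reactants: 27 epoxy triol
Product: 28 (R)-[(1S,2R,3aS,7R,7aS)-4-bromo-2,7-dihydroxy-3a,7-dimethyl-2,3,3a,6,7,7a-hexahydro-1H-inden-1-yl][(1R)-4-bromo-1-hydroxy-3,3-dimethylcyclohex-4-en-1-yl]methanol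
Conditions: LiAlH4, THF, −20 to 0 °C
Reagents that add atoms: none
Why: hydride opens the vinyl epoxide by SN2 attack at the allylic secondary carbon C6′ and leaves the tertiary C1′–OH, SN2′ attack at C4′ being blocked by bromine and the adjacent quaternary carbon.

Step 21
Reactants: 28 tetraol
Product: 29 2-O-triethylsilyl ether of 28
Conditions: TESCl, imidazole, DMF, 0 °C
Reagents that add atoms: chlorotriethylsilane CC[Si](Cl)(CC)CC
Why: silylation should discriminate the two secondary alcohols, since C2–OH on the cyclopentane is accessible while C8–OH is flanked by the quaternary C1′ carbinol and the ring methine.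

Step 22
Reactants: 29 2-O-triethylsilyl ether of 28
Product: 30 8-O-acetate of 29
Conditions: Ac2O, DMAP (cat.), Et3N, CH2Cl2, rt
Reagents that add atoms: acetic anhydride CC(=O)OC(C)=O
Why: DMAP-catalysed acylation acts on the only free secondary alcohol (C8–OH), the tertiary alcohols at C7 and C1′ not reacting at room temperature.

Step 23
Reactants: 30 8-O-acetate of 29
Product: 31 (R)-[(1S,2R,3aS,7R,7aS)-4-bromo-2,7-dihydroxy-3a,7-dimethyl-2,3,3a,6,7,7a-hexahydro-1H-inden-1-yl][(1R)-4-bromo-1-hydroxy-3,3-dimethylcyclohex-4-en-1-yl]methyl acetate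
Conditions: HF·pyridine, THF, 0 °C
Reagents that add atoms: none
Why: fluoride removes the secondary TES ether under mildly acidic conditions that should not promote acetyl migration to C2–OH.

Step 24
Reactants: 31 bis(vinyl bromide) monoacetate
Product: 32 (R)-[(1S,2R,3aS,4S,7R,7aS)-4-bromo-2,7-dihydroxy-3a,7-dimethyloctahydro-1H-inden-1-yl][(1R,4S)-4-bromo-1-hydroxy-3,3-dimethylcyclohexyl]methyl acetate (CNP0166243.1)
Conditions: Mn(dpm)3 (10 mol%), PhSiH3, t-BuOOH, i-PrOH, rt
Reagents that add atoms: none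
Why: in this metal-hydride H-atom-transfer hydrogenation H• adds to C5 and C5′ and each α-bromo radical (C4, C4′) takes its second hydrogen axially, anti to the axial methyl on the neighbouring quaternary carbon, so both bromines should end equatorial (4β-Br cis to the angular methyl, C4′–Br cis to C1′–OH) with the C–Br bonds kept.

**Compound list**

1 | methyl 2,5-dihydrothiophene-3-carboxylate 1,1-dioxide | COC(=O)C1=CCS(=O)(=O)C1 | starting material
2 | 1,1-dibromo-2-methylprop-1-ene | CC(C)=C(Br)Br | starting material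
3 | potassium (1Z)-3-(methoxycarbonyl)buta-1,3-diene-1-sulfinate | [K+].[O-]S(=O)/C=C\C(=C)C(=O)OC | intermediate
4 | methyl (3Z)-5-bromo-6-methyl-2-methylidenehepta-3,5-dienoate | C=C(C(=O)OC)/C=C\C(Br)=C(C)C | intermediate
5 | methyl 4-bromo-5,5-dimethylcyclohexa-1,3-diene-1-carboxylate | COC(=O)C1=CC=C(Br)C(C)(C)C1 | intermediate
6 | (4-bromo-5,5-dimethylcyclohexa-1,3-dien-1-yl)methanol | OCC1=CC=C(Br)C(C)(C)C1 | intermediate
7 | 4-bromo-5,5-dimethylcyclohexa-1,3-diene-1-carbaldehyde | O=CC1=CC=C(Br)C(C)(C)C1 | intermediate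
8 | 2-methylcyclohexane-1,3-dione | CC1C(=O)CCCC1=O | starting material
9 | allyl bromide | C=CCBr | starting material
10 | 2-allyl-2-methylcyclohexane-1,3-dione | C=CCC1(C)C(=O)CCCC1=O | intermediate
11 | (2S,3S)-2-allyl-3-hydroxy-2-methylcyclohexan-1-one | O=C1CCC[C@H](O)[C@]1(C)CC=C | intermediate
12 | (6S,7S)-6-allyl-6-methyl-1,4-dioxaspiro[4.5]decan-7-ol | O[C@H]1CCCC2(OCCO2)[C@@]1(C)CC=C | intermediate
13 | (6S)-6-allyl-6-methyl-1,4-dioxaspiro[4.5]decan-7-one | O=C1CCCC2(OCCO2)[C@@]1(C)CC=C | intermediate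
14 | (6S)-6-allyl-6,8-dimethyl-1,4-dioxaspiro[4.5]decan-7-one (epimers at the new methyl carbon) | O=C1C(C)CCC2(OCCO2)[C@@]1(C)CC=C | intermediate
15 | (6S)-6,8-dimethyl-6-(2-oxopropyl)-1,4-dioxaspiro[4.5]decan-7-one | O=C1C(C)CCC2(OCCO2)[C@@]1(C)CC(C)=O | intermediate
16 | (3aS)-4,4-ethylenedioxy-3a,7-dimethyl-3,3a,4,5,6,7-hexahydro-2H-inden-2-one | O=C1C=C2C(C)CCC3(OCCO3)[C@@]2(C)C1 | intermediate
17 | (3aS)-2-(tert-butyldimethylsilyloxy)-4,4-ethylenedioxy-3a,7-dimethyl-3a,4,5,6-tetrahydro-3H-indene | CC1=C2C=C(O[Si](C)(C)C(C)(C)C)C[C@]2(C)C3(OCCO3)CC1 | intermediate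
18 | (3aS,7R)-4,4-ethylenedioxy-7-hydroxy-3a,7-dimethyl-3,3a,4,5,6,7-hexahydro-2H-inden-2-one | O=C1C=C2[C@](C)(O)CCC3(OCCO3)[C@@]2(C)C1 | intermediate
19 | (3aS,7R)-7-hydroxy-3a,7-dimethyl-3,3a,6,7-tetrahydro-2H-indene-2,4(5H)-dione | O=C1C=C2[C@](C)(O)CCC(=O)[C@@]2(C)C1 | intermediate
20 | 7-O-trimethylsilyl ether of 19 | O=C1C=C2[C@](C)(O[Si](C)(C)C)CCC(=O)[C@@]2(C)C1 | intermediate
21 | (3aS,7R,7aS)-3a,7-dimethyl-2-(triethylsilyloxy)-7-(trimethylsilyloxy)-3,3a,5,6,7,7a-hexahydro-4H-inden-4-one | CC[Si](CC)(CC)OC1=C[C@@H]2[C@](C)(O[Si](C)(C)C)CCC(=O)[C@@]2(C)C1 | intermediate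
22 | (3aS,7R,7aS)-3a,7-dimethyl-2-(triethylsilyloxy)-7-(trimethylsilyloxy)-3a,6,7,7a-tetrahydro-3H-inden-4-yl triflate | CC[Si](CC)(CC)OC1=C[C@@H]2[C@](C)(O[Si](C)(C)C)CC=C(OS(=O)(=O)C(F)(F)F)[C@@]2(C)C1 | intermediate
23 | (3aS,7R,7aS)-4-bromo-3a,7-dimethyl-2-(triethylsilyloxy)-7-(trimethylsilyloxy)-3a,6,7,7a-tetrahydro-3H-indene | CC[Si](CC)(CC)OC1=C[C@@H]2[C@](C)(O[Si](C)(C)C)CC=C(Br)[C@@]2(C)C1 | intermediate
24 | 8-O-triethylsilyl, 7-O-trimethylsilyl ether of 25 | CC[Si](CC)(CC)O[C@H]([C@@H]1C(=O)C[C@]2(C)C(Br)=CC[C@@](C)(O[Si](C)(C)C)[C@@H]12)C1=CC=C(Br)C(C)(C)C1 | intermediate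
25 | (1R,3aS,7R,7aS)-4-bromo-1-[(R)-(4-bromo-5,5-dimethylcyclohexa-1,3-dien-1-yl)(hydroxy)methyl]-7-hydroxy-3a,7-dimethyl-1,3,3a,6,7,7a-hexahydro-2H-inden-2-one | O[C@H]([C@@H]1C(=O)C[C@]2(C)C(Br)=CC[C@@](C)(O)[C@@H]12)C1=CC=C(Br)C(C)(C)C1 | intermediate
26 | (R)-[(1S,2R,3aS,7R,7aS)-4-bromo-2,7-dihydroxy-3a,7-dimethyl-2,3,3a,6,7,7a-hexahydro-1H-inden-1-yl](4-bromo-5,5-dimethylcyclohexa-1,3-dien-1-yl)methanol | O[C@H]([C@@H]1[C@H](O)C[C@]2(C)C(Br)=CC[C@@](C)(O)[C@@H]12)C1=CC=C(Br)C(C)(C)C1 | intermediate
27 | C1′–C6′ epoxide of 26, ring B (1R,6R)-4-bromo-3,3-dimethyl-7-oxabicyclo[4.1.0]hept-4-en-1-yl | O[C@H]([C@@H]1[C@H](O)C[C@]2(C)C(Br)=CC[C@@](C)(O)[C@@H]12)[C@@]12O[C@@H]1C=C(Br)C(C)(C)C2 | intermediate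
28 | (R)-[(1S,2R,3aS,7R,7aS)-4-bromo-2,7-dihydroxy-3a,7-dimethyl-2,3,3a,6,7,7a-hexahydro-1H-inden-1-yl][(1R)-4-bromo-1-hydroxy-3,3-dimethylcyclohex-4-en-1-yl]methanol | O[C@H]([C@@H]1[C@H](O)C[C@]2(C)C(Br)=CC[C@@](C)(O)[C@@H]12)[C@@]1(O)CC=C(Br)C(C)(C)C1 | intermediate
29 | 2-O-triethylsilyl ether of 28 | O[C@H]([C@@H]1[C@H](O[Si](CC)(CC)CC)C[C@]2(C)C(Br)=CC[C@@](C)(O)[C@@H]12)[C@@]1(O)CC=C(Br)C(C)(C)C1 | intermediate
30 | 8-O-acetate of 29 | CC(=O)O[C@H]([C@@H]1[C@H](O[Si](CC)(CC)CC)C[C@]2(C)C(Br)=CC[C@@](C)(O)[C@@H]12)[C@@]1(O)CC=C(Br)C(C)(C)C1 | intermediate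
31 | (R)-[(1S,2R,3aS,7R,7aS)-4-bromo-2,7-dihydroxy-3a,7-dimethyl-2,3,3a,6,7,7a-hexahydro-1H-inden-1-yl][(1R)-4-bromo-1-hydroxy-3,3-dimethylcyclohex-4-en-1-yl]methyl acetate | CC(=O)O[C@H]([C@@H]1[C@H](O)C[C@]2(C)C(Br)=CC[C@@](C)(O)[C@@H]12)[C@@]1(O)CC=C(Br)C(C)(C)C1 | intermediate
32 | (R)-[(1S,2R,3aS,4S,7R,7aS)-4-bromo-2,7-dihydroxy-3a,7-dimethyloctahydro-1H-inden-1-yl][(1R,4S)-4-bromo-1-hydroxy-3,3-dimethylcyclohexyl]methyl acetate | CC(=O)O[C@H]([C@@H]1[C@H](O)C[C@]2(C)[C@@H](Br)CC[C@@](C)(O)[C@@H]12)[C@@]1(O)CC[C@H](Br)C(C)(C)C1 | target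

**Step count**

Total steps: 24. Longest linear sequence: 21 (steps 4–24); the ring-B branch is steps 1–3.

**Steps most likely to fail**

Step 1 (Proposed new method). The electron-poor dienyl sulfinate may oligomerise, the dibromide may couple twice, or the triene may fail to close at a temperature the diene survives. Fallback with known chemistry, from 1 back to 5: 1 is heated with 1,1-dimethoxy-2-methylprop-1-ene (COC(OC)=C(C)C) in toluene at 120 °C in a sealed tube. Cheletropic loss of SO2 releases 2-(methoxycarbonyl)buta-1,3-diene, which is trapped in an inverse-electron-demand Diels–Alder reaction (para orientation) to give methyl 4,4-dimethoxy-5,5-dimethylcyclohex-1-ene-1-carboxylate F1. Aqueous HCl in THF then gives methyl 5,5-dimethyl-4-oxocyclohex-1-ene-1-carboxylate F2. Triphenyl phosphite, bromine and Et3N in CH2Cl2 convert the ketone through its conjugated dienol into the vinyl bromide 5.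

Step 17. Simple diastereoselection at C8 may be poor (anti instead of syn addition), or the adduct may undergo retro-aldol cleavage during desilylation. Fallback, from 25 (taken on as its mixture with the C8 epimer F3) back to 26: L-Selectride in THF at −78 °C reduces the C2 ketone from the β-face, anti to the side chain, to give 26 together with the C8-epimeric diol F4. MnO2 oxidises only the dienylic C8–OH of both, which merges them into the single dienone F5. Narasaka–Prasad reduction of F5 (Et2BOMe, NaBH4), now directed by the 2α-OH, delivers hydride to C8 and gives the 1,3-syn diol 26.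

Step 24. Bromine may be lost by hydrodebromination, H-atom transfer to the hindered electron-poor bromoalkenes may be incomplete, or facial control at C4 or C4′ may be poor. Fallback, from 31 back to 32 with no new compound: diimide generated from 2-nitrobenzenesulfonylhydrazide and Et3N in CH2Cl2/MeOH at rt. It transfers H2 in a concerted syn fashion to the less hindered face of each bromoalkene (the α-face of C4=C5, anti to the angular methyl; the face of C4′=C5′ anti to the axial C1′–OH and the pseudoaxial C3′ methyl). Steric approach control, without radical or metal intermediates, should give the same two equatorial bromides.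

**Further compounds**

F1 | step 1 | methyl 4,4-dimethoxy-5,5-dimethylcyclohex-1-ene-1-carboxylate | COC(=O)C1=CCC(OC)(OC)C(C)(C)C1
F2 | step 1 | methyl 5,5-dimethyl-4-oxocyclohex-1-ene-1-carboxylate | COC(=O)C1=CCC(=O)C(C)(C)C1
F3 | step 17 | C8 epimer of 25, (1R,3aS,7R,7aS)-4-bromo-1-[(S)-(4-bromo-5,5-dimethylcyclohexa-1,3-dien-1-yl)(hydroxy)methyl]-7-hydroxy-3a,7-dimethyl-1,3,3a,6,7,7a-hexahydro-2H-inden-2-one | O[C@@H]([C@@H]1C(=O)C[C@]2(C)C(Br)=CC[C@@](C)(O)[C@@H]12)C1=CC=C(Br)C(C)(C)C1
F4 | step 17 | C8 epimer of 26 (2α-OH, 8S) | O[C@@H]([C@@H]1[C@H](O)C[C@]2(C)C(Br)=CC[C@@](C)(O)[C@@H]12)C1=CC=C(Br)C(C)(C)C1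
F5 | step 17 | [(1S,2R,3aS,7R,7aS)-4-bromo-2,7-dihydroxy-3a,7-dimethyl-2,3,3a,6,7,7a-hexahydro-1H-inden-1-yl](4-bromo-5,5-dimethylcyclohexa-1,3-dien-1-yl)methanone | O=C([C@@H]1[C@H](O)C[C@]2(C)C(Br)=CC[C@@](C)(O)[C@@H]12)C1=CC=C(Br)C(C)(C)C1
F0 | step 24 | none | none
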